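A direct plan would set C2 first by asymmetric transfer hydrogenation of a β-keto Weinreb amide (hydroxy amide A1), hang A1 on a cyclobutenone (vinylogous ester A2), grow ring A by thermal benzannulation of A2 with silyl ynol ether A3, silylate and iodinate the new ring to give aryl iodide A4, and close ring C from A4 by iodine–lithium exchange onto the amide.
Its weakest steps would be: the benzannulation, which would join both fragments at 110 °C through a reluctant alkoxycyclobutenone while the benzylic ether could eliminate, leaving ring closure and C2 to chance;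
the iodination leading to aryl iodide A4, which would have to hit a position between two bulky ethers beside two nucleophilic alkenes;
the lithiation–acylation of A4, which, on the most precious material, would risk silyl shift and β-elimination of the aryloxide.
Half of the steps would only rebuild a phloroglucinol ring that can be bought.

**Plan of the new route**
The retrosynthesis cuts C2–C1′ first (ring B leaves as an arylboronic acid, ring C becomes a 4H-chromen-4-one), then O1–C2 and C4–C4a of ring C, then the C6–geranyl bond.
Ring A is bought, ring C is closed on it as an achiral chromone, and ring B is joined last, in the step that creates C2.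
Two features allow this: C2 is the β-carbon of the C4 ketone within ring C and bears ring B as its only exocyclic carbon; and the geranyl carbon C6 lies para to C8a (O1) between O5 and O7, so the ring A phenol has a mirror plane, its two ortho carbons are equivalent, and no C6/C8 choice arises.
No benzannulation, no halogenation beside the alkenes and no organolithium on an advanced intermediate remain; C2 is made in the last C–C bond formation and then meets only dilute acid.

Key step: step 9

Assumption: 1,3-bis(methoxymethoxy)benzene and both antipodes of MeO-F12-BIPHEP are taken as purchasable; the former is otherwise one step from resorcinol (MeOCH2Cl, iPr2NEt).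

**Step 1**
Reactants: 1 1,3-bis(methoxymethoxy)benzene
Product: 3 3,5-bis(methoxymethoxy)phenol, via aryl pinacol boronate 2 (not isolated)
Conditions: [Ir(OMe)(cod)]2 (1.5 mol%), 4,4′-di-tert-butyl-2,2′-bipyridine (3 mol%), B2pin2 (1.0 equiv), THF, 80 °C; then 30% H2O2, aq. NaOH, 0 °C → rt
Reagents that add atoms: hydrogen peroxide, OO
Why: Iridium-catalysed C–H borylation of a 1,3-disubstituted arene is sterically controlled and should go to C5, the only C–H without an ortho substituent, and oxidation of the boronate in the same flask should give the 3,5-disubstituted phenol (one-pot borylation–oxidation).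

**Step 2**
Reactants: 3 3,5-bis(methoxymethoxy)phenol
Product: 4 [3,5-bis(methoxymethoxy)phenoxy]triisopropylsilane
Conditions: iPr3SiCl (1.1 equiv), imidazole (2 equiv), DMF, rt
Reagents that add atoms: triisopropylsilyl chloride, CC(C)[Si](Cl)(C(C)C)C(C)C
Why: Imidazole-promoted silylation of the phenol masks the acidic proton with a bulky, non-coordinating group that, unlike the acetal ethers, should not direct lithiation to its own ortho positions.

**Step 3**
Reactants: 4 [3,5-bis(methoxymethoxy)phenoxy]triisopropylsilane; 5 geranyl bromide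
Product: 8 4-[(E)-3,7-dimethylocta-2,6-dienyl]-3,5-bis(methoxymethoxy)phenol, via aryllithium 6 (not isolated), via geranylated silyl ether 7 (not isolated)
Conditions: n-BuLi (1.15 equiv), THF, 0 °C; CuBr·SMe2 (10 mol%), 5 (0.9 equiv), −40 → 0 °C; then Bu4NF (3 equiv), 0 °C → rt; aq. NH4Cl
Reagents that add atoms: none
Why: Directed ortho-metalation should take place only at the C–H between the two OCH2OMe groups, which both acidify and chelate it; copper-catalysed SN2 coupling of the aryllithium with the primary allylic bromide (kept limiting so that none is left to O-alkylate the phenoxide) retains the E alkene, and fluoride then cleaves the aryl silyl ether in the same flask.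

**Step 4**
Reactants: 8 4-[(E)-3,7-dimethylocta-2,6-dienyl]-3,5-bis(methoxymethoxy)phenol
Product: 9 3-[(E)-3,7-dimethylocta-2,6-dienyl]-6-hydroxy-2,4-bis(methoxymethoxy)benzaldehyde
Conditions: MgCl2 (2 equiv), Et3N (4 equiv), (CH2O)n (6 equiv), MeCN, 75 °C; dilute HCl work-up at 0 °C
Reagents that add atoms: paraformaldehyde (as formaldehyde), C=O
Why: Magnesium-mediated ortho-formylation of a phenol (Casnati–Skattebøl) delivers formaldehyde to an ortho carbon only and a second formaldehyde oxidises the salicyl alkoxide; the two ortho carbons of 8 are equivalent through its mirror plane, so a single aldehyde should form, and the basic medium spares acetals and alkenes.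

**Step 5**
Reactants: 9 3-[(E)-3,7-dimethylocta-2,6-dienyl]-6-hydroxy-2,4-bis(methoxymethoxy)benzaldehyde; 10 ethynylmagnesium bromide
Product: 11 1-{3-[(E)-3,7-dimethylocta-2,6-dienyl]-6-hydroxy-2,4-bis(methoxymethoxy)phenyl}prop-2-yn-1-ol (racemic)
Conditions: 10 (3 equiv), THF, 0 °C → rt; sat. aq. NH4Cl, 0 °C; crude product used at once
Reagents that add atoms: none
Why: 1,2-Addition of an alkynyl Grignard reagent to the aldehyde of the magnesium phenoxide (the first equivalent is consumed by the phenol) should give the carbinol, whose racemic centre is removed in the next step and which is carried on crude after a neutral work-up because o-hydroxybenzylic alcohols ionise in acid.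

**Step 6**
Reactants: 11 1-{3-[(E)-3,7-dimethylocta-2,6-dienyl]-6-hydroxy-2,4-bis(methoxymethoxy)phenyl}prop-2-yn-1-ol
Product: 14 6-[(E)-3,7-dimethylocta-2,6-dienyl]-5,7-bis(methoxymethoxy)-4H-chromen-4-one, via ynone 12 (not isolated), via diethylamino enone 13 (not isolated)
Conditions: MnO2 (activated, 15 equiv), CH2Cl2, rt; filtration; Et2NH (2 equiv), EtOH, rt; then AcOH (2 equiv), 60 °C
Reagents that add atoms: none
Why: MnO2 should oxidise the benzylic–propargylic alcohol selectively to the ynone, conjugate addition of diethylamine gives the enaminone (which avoids 5-exo closure to a benzofuranone), and the free phenol, the only ortho oxygen not masked as an acetal, closes ring C by 6-endo addition–elimination at C2 with loss of the amine, so that the geranyl group ends at C6.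

**Step 7**
Reactants: 15 4-bromobenzene-1,2-diol
Product: 16 4-bromo-1,2-bis(methoxymethoxy)benzene
Conditions: MeOCH2Cl (2.5 equiv), iPr2NEt (3 equiv), CH2Cl2, 0 °C → rt
Reagents that add atoms: chloromethyl methyl ether, COCCl
Why: Base-promoted O-alkylation of both catechol hydroxyls gives acetal ethers that tolerate organolithium reagents and water and can later leave together with those of ring A.

**Step 8**
Reactants: 16 4-bromo-1,2-bis(methoxymethoxy)benzene
Product: 19 [3,4-bis(methoxymethoxy)phenyl]boronic acid, via aryllithium 17 (not isolated), via lithium triisopropoxyborate 18 (not isolated)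
Conditions: n-BuLi (1.1 equiv), THF, −78 °C; B(OiPr)3 (1.5 equiv), −78 °C → rt; sat. aq. NH4Cl
Reagents that add atoms: triisopropyl borate, CC(C)OB(OC(C)C)OC(C)C; water, O
Why: Bromine–lithium exchange at −78 °C is faster than ortho-deprotonation, the aryllithium is trapped by the borate ester, and hydrolysis of the ate complex at pH 5–6 should release the boronic acid without touching the acetals.

**Step 9**
Reactants: 14 6-[(E)-3,7-dimethylocta-2,6-dienyl]-5,7-bis(methoxymethoxy)-4H-chromen-4-one; 19 [3,4-bis(methoxymethoxy)phenyl]boronic acid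
Product: 20 (2S)-2-[3,4-bis(methoxymethoxy)phenyl]-6-[(E)-3,7-dimethylocta-2,6-dienyl]-5,7-bis(methoxymethoxy)-2,3-dihydro-4H-chromen-4-one
Conditions: [Rh(OH)(cod)]2 (2.5 mol%), (S)-MeO-F12-BIPHEP [(S)-2,2′-bis[bis(3,4,5-trifluorophenyl)phosphino]-6,6′-dimethoxy-1,1′-biphenyl] (5.5 mol%), 19 (3 equiv), toluene/H2O (10:1), 30 °C
Reagents that add atoms: none
Why: Transmetalation from boron gives an aryl complex of monovalent rhodium, the C2=C3 bond of the chromone inserts into the Rh–aryl bond so that C2–C1′ forms, and water protonates the resulting oxa-π-allyl rhodium enolate to release the flavanone and the Rh–OH species (Hayashi–Miyaura asymmetric 1,4-addition, a reaction type known for chromones with electron-poor biaryl bisphosphines). No ring is closed here: ring C is already present as the planar pyranone, and the step turns its C2 into the stereocentre while joining ring B. C2 is the only new stereocentre and is set by the catalyst, which distinguishes the two faces of the C2=C3 bond at the insertion; by analogy with the sense of (S)-biaryl bisphosphine rhodium catalysts on 2-cyclohexenone (the ring oxygen taking the place of C4) the (S)-ligand should give (2S), which is to be confirmed by circular dichroism at this stage, the (R)-ligand being used otherwise. The step needs 1,4- over 1,2-addition, no reaction at the two trisubstituted alkenes and no ring opening of the product: the base-free, near-ambient conditions allowed by the electron-poor ligand, the absence of any free phenol (all four are acetals, so no phenoxide can drive a retro-oxa-Michael opening) and the inertness of unactivated trisubstituted alkenes toward aryl–rhodium insertion should secure this. The excess of boronic acid covers protodeboronation of the electron-rich aryl group.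

**Step 10**
Reactants: 20 (2S)-2-[3,4-bis(methoxymethoxy)phenyl]-6-[(E)-3,7-dimethylocta-2,6-dienyl]-5,7-bis(methoxymethoxy)-2,3-dihydro-4H-chromen-4-one
Product: 21 nymphaeol A
Conditions: HCl (1.5 M) in MeOH/THF (3:1), 40 °C, stopped at full conversion
Reagents that add atoms: none
Why: Acid-catalysed acetal exchange with methanol should remove all four methoxymethyl groups as dimethoxymethane; C2 of a flavanone is configurationally stable in dilute acid (opening needs a phenoxide), and this acidity lies below that at which a geranyl group cyclises onto a neighbouring phenol.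

**Compound list**
1 | 1,3-bis(methoxymethoxy)benzene | COCOc1cccc(OCOC)c1 | starting material
2 | 2-[3,5-bis(methoxymethoxy)phenyl]-4,4,5,5-tetramethyl-1,3,2-dioxaborolane | COCOc1cc(OCOC)cc(B2OC(C)(C)C(C)(C)O2)c1 | intermediate
3 | 3,5-bis(methoxymethoxy)phenol | COCOc1cc(O)cc(OCOC)c1 | intermediate
4 | [3,5-bis(methoxymethoxy)phenoxy]triisopropylsilane | COCOc1cc(OCOC)cc(O[Si](C(C)C)(C(C)C)C(C)C)c1 | intermediate
5 | geranyl bromide, (E)-1-bromo-3,7-dimethylocta-2,6-diene | CC(C)=CCC/C(C)=C/CBr | starting material
6 | [2,6-bis(methoxymethoxy)-4-(triisopropylsilyloxy)phenyl]lithium | COCOc1cc(O[Si](C(C)C)(C(C)C)C(C)C)cc(OCOC)c1[Li] | intermediate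
7 | {4-[(E)-3,7-dimethylocta-2,6-dienyl]-3,5-bis(methoxymethoxy)phenoxy}triisopropylsilane | CC(C)=CCC/C(C)=C/Cc1c(OCOC)cc(O[Si](C(C)C)(C(C)C)C(C)C)cc1OCOC | intermediate
8 | 4-[(E)-3,7-dimethylocta-2,6-dienyl]-3,5-bis(methoxymethoxy)phenol | CC(C)=CCC/C(C)=C/Cc1c(OCOC)cc(O)cc1OCOC | intermediate
9 | 3-[(E)-3,7-dimethylocta-2,6-dienyl]-6-hydroxy-2,4-bis(methoxymethoxy)benzaldehyde | CC(C)=CCC/C(C)=C/Cc1c(OCOC)cc(O)c(C=O)c1OCOC | intermediate
10 | ethynylmagnesium bromide | C#C[Mg]Br | starting material
11 | 1-{3-[(E)-3,7-dimethylocta-2,6-dienyl]-6-hydroxy-2,4-bis(methoxymethoxy)phenyl}prop-2-yn-1-ol (racemic) | CC(C)=CCC/C(C)=C/Cc1c(OCOC)cc(O)c(C(O)C#C)c1OCOC | intermediate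
12 | 1-{3-[(E)-3,7-dimethylocta-2,6-dienyl]-6-hydroxy-2,4-bis(methoxymethoxy)phenyl}prop-2-yn-1-one | CC(C)=CCC/C(C)=C/Cc1c(OCOC)cc(O)c(C(=O)C#C)c1OCOC | intermediate
13 | (E)-3-(diethylamino)-1-{3-[(E)-3,7-dimethylocta-2,6-dienyl]-6-hydroxy-2,4-bis(methoxymethoxy)phenyl}prop-2-en-1-one | CC(C)=CCC/C(C)=C/Cc1c(OCOC)cc(O)c(C(=O)/C=C/N(CC)CC)c1OCOC | intermediate
14 | 6-[(E)-3,7-dimethylocta-2,6-dienyl]-5,7-bis(methoxymethoxy)-4H-chromen-4-one | CC(C)=CCC/C(C)=C/Cc1c(OCOC)cc2occc(=O)c2c1OCOC | intermediate
15 | 4-bromobenzene-1,2-diol | Oc1ccc(Br)cc1O | starting material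
16 | 4-bromo-1,2-bis(methoxymethoxy)benzene | COCOc1ccc(Br)cc1OCOC | intermediate
17 | [3,4-bis(methoxymethoxy)phenyl]lithium | COCOc1ccc([Li])cc1OCOC | intermediate
18 | lithium [3,4-bis(methoxymethoxy)phenyl]triisopropoxyborate | COCOc1ccc([B-](OC(C)C)(OC(C)C)OC(C)C)cc1OCOC.[Li+] | intermediate
19 | [3,4-bis(methoxymethoxy)phenyl]boronic acid | COCOc1ccc(B(O)O)cc1OCOC | intermediate
20 | (2S)-2-[3,4-bis(methoxymethoxy)phenyl]-6-[(E)-3,7-dimethylocta-2,6-dienyl]-5,7-bis(methoxymethoxy)-2,3-dihydro-4H-chromen-4-one | CC(C)=CCC/C(C)=C/Cc1c(OCOC)cc2c(c1OCOC)C(=O)C[C@@H](c1ccc(OCOC)c(OCOC)c1)O2 | intermediate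
21 | nymphaeol A, (2S)-2-(3,4-dihydroxyphenyl)-6-[(E)-3,7-dimethylocta-2,6-dienyl]-5,7-dihydroxy-2,3-dihydro-4H-chromen-4-one | CC(C)=CCC/C(C)=C/Cc1c(O)cc2c(c1O)C(=O)C[C@@H](c1ccc(O)c(O)c1)O2 | target

**Step count and risks**
Total step count: 10. Longest linear sequence: 8 steps (steps 1 to 6, 9 and 10); steps 7 and 8 form the side branch to boronic acid 19.

The three steps most likely to fail, in order of risk:

Step 9. Insertion at the electron-rich chromone, whose C4 carbonyl is flanked by the C5 acetal, may be slow enough for protodeboronation to consume the boronic acid, and facial selectivity may be poor or eroded by reversible ring opening. The fallback sets out from chromone 14 and boronic acid 19 and replaces catalyst control by resolution. The same addition under the more reactive ligand-free diene complex ([Rh(OH)(cod)]2, dioxane/H2O, 50 °C) should give the racemic flavanone F1. Kinetic resolution by asymmetric transfer hydrogenation (Cp*RhCl[(R,R)-TsDPEN] or its antipode, whichever reduces the (R)-ketone faster, HCO2H/Et3N, EtOAc) should then convert the (R)-enantiomer into the cis-(2R,4R)-flavan-4-ol F2 and leave the (S)-ketone, which is separated by chromatography. The route is rejoined at 20.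

Step 6. The o-hydroxybenzylic alcohol may ionise to an o-quinone methide before it is oxidised, the electron-rich free phenol may be attacked by MnO2, or the ynone may close in the 5-exo mode. The fallback sets out from phenol 8 and avoids the carbinol altogether. Acetylation (Ac2O, pyridine) should give the aryl acetate F3. Photo-Fries rearrangement (hν 254 nm, cyclohexane) should move the acetyl group to one of the two equivalent ortho carbons, the para position being blocked by the geranyl group, to give the o-hydroxyacetophenone F4. Condensation with Me2NCH(OMe)2 (toluene, 90 °C) should give the dimethylamino enone F5, which AcOH cyclises with loss of dimethylamine. The route is rejoined at chromone 14.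

Step 3. Lithiation may compete at the position beside the silyl ether, the aryl nucleophile may attack the allylic bromide in the SN2′ sense to give the branched isomer, or the liberated phenoxide may be O-alkylated. The fallback sets out from arene 1 and reverses the order of C–C and C–O bond formation. Lithiation of 1 between its two acetal ethers (n-BuLi, THF, 0 °C), the only doubly activated site, should give the aryllithium F6. Copper-catalysed coupling with geranyl bromide 5 should give 2-geranyl-1,3-bis(methoxymethoxy)benzene F7. Iridium-catalysed C–H borylation ([Ir(OMe)(cod)]2, 4,4′-di-tert-butyl-2,2′-bipyridine, B2pin2) at the only C–H without an ortho substituent, para to the geranyl group, should give the boronate F8, and H2O2/NaOH oxidises it to the phenol. The route is rejoined at 8, and steps 1 and 2 are no longer needed.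

**Further compounds**
F1 | step 9 | racemic 2-[3,4-bis(methoxymethoxy)phenyl]-6-[(E)-3,7-dimethylocta-2,6-dienyl]-5,7-bis(methoxymethoxy)-2,3-dihydro-4H-chromen-4-one | CC(C)=CCC/C(C)=C/Cc1c(OCOC)cc2c(c1OCOC)C(=O)CC(c1ccc(OCOC)c(OCOC)c1)O2
F2 | step 9 | (2R,4R)-2-[3,4-bis(methoxymethoxy)phenyl]-6-[(E)-3,7-dimethylocta-2,6-dienyl]-5,7-bis(methoxymethoxy)chroman-4-ol | CC(C)=CCC/C(C)=C/Cc1c(OCOC)cc2c(c1OCOC)[C@H](O)C[C@H](c1ccc(OCOC)c(OCOC)c1)O2
F3 | step 6 | 4-[(E)-3,7-dimethylocta-2,6-dienyl]-3,5-bis(methoxymethoxy)phenyl acetate | CC(C)=CCC/C(C)=C/Cc1c(OCOC)cc(OC(C)=O)cc1OCOC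
F4 | step 6 | 1-{3-[(E)-3,7-dimethylocta-2,6-dienyl]-6-hydroxy-2,4-bis(methoxymethoxy)phenyl}ethanone | CC(C)=CCC/C(C)=C/Cc1c(OCOC)cc(O)c(C(C)=O)c1OCOC
F5 | step 6 | (E)-3-(dimethylamino)-1-{3-[(E)-3,7-dimethylocta-2,6-dienyl]-6-hydroxy-2,4-bis(methoxymethoxy)phenyl}prop-2-en-1-one | CC(C)=CCC/C(C)=C/Cc1c(OCOC)cc(O)c(C(=O)/C=C/N(C)C)c1OCOC
F6 | step 3 | [2,6-bis(methoxymethoxy)phenyl]lithium | COCOc1cccc(OCOC)c1[Li]
F7 | step 3 | 2-[(E)-3,7-dimethylocta-2,6-dienyl]-1,3-bis(methoxymethoxy)benzene | CC(C)=CCC/C(C)=C/Cc1c(OCOC)cccc1OCOC
F8 | step 3 | 2-{4-[(E)-3,7-dimethylocta-2,6-dienyl]-3,5-bis(methoxymethoxy)phenyl}-4,4,5,5-tetramethyl-1,3,2-dioxaborolane | CC(C)=CCC/C(C)=C/Cc1c(OCOC)cc(B2OC(C)(C)C(C)(C)O2)cc1OCOC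
A1 | direct plan | (S)-3-[3,4-bis(tert-butyldimethylsilyloxy)phenyl]-3-hydroxy-N-methoxy-N-methylpropanamide | CON(C)C(=O)C[C@@H](c1ccc(O[Si](C)(C)C(C)(C)C)c(O[Si](C)(C)C(C)(C)C)c1)O
A2 | direct plan | (S)-3-[3,4-bis(tert-butyldimethylsilyloxy)phenyl]-N-methoxy-N-methyl-3-[(3-oxocyclobut-1-en-1-yl)oxy]propanamide | CON(C)C(=O)C[C@@H](c1ccc(O[Si](C)(C)C(C)(C)C)c(O[Si](C)(C)C(C)(C)C)c1)OC1=CC(=O)C1
A3 | direct plan | (E)-5,9-dimethyldeca-4,8-dien-1-ynyl triisopropylsilyl ether | CC(C)=CCC/C(C)=C/CC#CO[Si](C(C)C)(C(C)C)C(C)C
A4 | direct plan | (S)-3-[3,4-bis(tert-butyldimethylsilyloxy)phenyl]-3-{4-[(E)-3,7-dimethylocta-2,6-dienyl]-2-iodo-3,5-bis(triisopropylsilyloxy)phenoxy}-N-methoxy-N-methylpropanamide | CC(C)=CCC/C(C)=C/Cc1c(O[Si](C(C)C)(C(C)C)C(C)C)cc(O[C@@H](CC(=O)N(C)OC)c2ccc(O[Si](C)(C)C(C)(C)C)c(O[Si](C)(C)C(C)(C)C)c2)c(I)c1O[Si](C(C)C)(C(C)C)C(C)C
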